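If each turnover frees one acid and that acid protonates a second nucleophile, each electrophile costs two nucleophiles. Reaction would then stop at 47.5% of the electrophile charged, half the equivalents of nucleophile. I called this the ceiling, and it would make the nucleophile the limiting reagent. If the free base caught the acid first, the ceiling would be higher:

62.5%

| flask | electrophile | nucleophile | free base | remark | time |
|---|---|---|---|---|---|
| birch | 13 mM | 0.95 equiv | 0.30 equiv | run made earlier |  |
| larch | 28 mM | 0.95 equiv | 0.30 equiv | run made earlier |  |
| alder | 19 mM | 0.95 equiv | 0.15 equiv | run made earlier |  |
| flask | 19 mM | 0.950 equiv | 0.300 equiv |  | 3.0 min |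

- birch (time / min: electrophile / %, product / %): 0.833: 72.6, 27.8; 2.00: 63.2, 39.2; 2.50: 61.8, 38.1; 4.00: 57.5, 44.3
- larch (time / min: electrophile / %, product / %): 0.833: 62.2, 38.8; 2.00: 55.5, 43.9; 2.50: 54.2, 45.3; 4.00: 53.4, 47.5
- alder (time / min: electrophile / %, product / %): 0.833: 66.1, 34.5; 2.00: 57.7, 42.2; 2.50: 57.1, 43.5; 4.00: 55.4, 45.4

(readings scatter by 1 percentage point)

- the earlier runs were read with a standard deviation of 1 percentage point
- a reading or a percentage of product counts all its forms, free or not
- the earlier runs do not show how much of nucleophile is bound; that part of a forecast is a guess

- part of the electrophile that has reacted at 3.0 min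
- share of free nucleophile in free nucleophile and protonated nucleophile together, at 3.0 min

I tested both ceilings on rates in larch. I assumed rate follows electrophile times free nucleophile, and took the fraction of the charge reacted at the third reading, 45.3%. Against the starting rate, the two pictures predict:

nucleophile catches the acid: 0.0253

free base catches it first: 0.198

Between its last two readings, larch made product at 0.0315 of its mean rate over the first interval. That ratio carries the scatter of the readings, and the first interval's mean only stands in for the starting rate. It lies nearer the first picture, so I dropped the higher ceiling.

Alder has the same nucleophile and the flask's concentration, though less free base. Read straight between its last two readings, at 3.0 min, its product gives 44.1%. Its electrophile loss gives 43.5%. I took their mean, 43.8%. The balance then gives a guessed free share: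

(nucleophile charged − reacted − reacted)/(nucleophile charged − reacted) = 14.5%

The forecast gave 44% and 15%, holding that “each turnover releases one acid equivalent”.

The flask gave 44.3% reacted and 7.82% free.

    electrophile + nucleophile ⇌ acid set free + product (K = 0.770, k = 0.900 /M/s)
    nucleophile + acid set free ⇌ protonated nucleophile, settled at all times (K = 1.00 × 10⁵ /M)
    acid set free + free base ⇌ salt of the base (K = 530 /M, k = 69.0 /M/s)
    crystals ⇌ product, rate k4*(cs4 - [product]) while solid is left; crystals form when [product] > cs4 (solubility = 13.0 mM, k = 3.20 /s)
    nucleophile ⇌ dormant form (K = 0.550, k = 0.00330 /s)

So the flask stood 3.2 percentage points under the ceiling, and its free share lay below my balance. At 3.00 min the dormant form in the flask amounted to 5.20% of the electrophile charged, and my balance had not counted it. A neighbouring flask held 0.570 equiv of nucleophile, with its other charges as in the flask. Its ceiling is 28.5%, and at 3.00 min it had reached 27.6%, with 3.1% of its nucleophile still unbound.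

The earlier runs and the new flask were computed on assumed constants, and the scatter is random.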